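Readings and results come from a simulation for an exercise; scatter was added.

If a level of links marks the end of a supply and not a balance, the number to follow is the chance that one second end group ends as a link. So we keep the books on second end groups, which we take to be the limiting reagent.

the same everywhere: first end groups 0.98 M
- east: second end groups 1 equiv; third end groups 1 equiv; the very flask that is asked about, followed so far
- north-west: second end groups 1 equiv; third end groups 0.67 equiv; run made earlier
- flask: second end groups 1.00 equiv; third end groups 1.00 equiv; time 6.0 h

- east (time / h: links / %): 0.500: 18.8; 1.50: 17.1; 3.00: 18.1; 4.00: 17.7; 6.00: 17.8
- north-west (time / h: links / %): 0.200: 23.8; 0.667: 23.1; 1.00: 23.1; 1.50: 22.9; 2.50: 22.6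

(each reading ± 0.3 percentage points)

- Wednesday's: change nothing and wait 2.0 h more
- Tuesday's: at 6.0 h take out 90 % of the links then present, then wait 2.0 h
- Thursday's: at 6.0 h add second end groups, 50.0 % of the amount charged, then wait 2.0 h
- Saturday's: at 6.0 h add first end groups, 50.0 % of the amount charged, then wait 2.0 h

- what is taken out of links is counted as made
- additions bring no volume worth counting

- links, in percent of the first end groups first charged, at 6.0 h
- the remedy with the largest gain of links, or "none" below 2 percentage points (Wednesday's / Tuesday's / Thursday's / Saturday's / none)
- links present, with what was taken out counted in, in percent of the first end groups first charged, after Wednesday's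
- links present, with what was taken out counted in, in percent of the first end groups first charged, after Saturday's

1. Charge. The east run and the north-west run each hold 1 equiv of second end groups, so a percentage of links is also a percentage of second end groups. Call this share p.

2. Links entry. The late east readings average 17.7 %, and the late north-west readings average 22.9 %.

3. Remainder entry. The rest, 1 − p, went unseen. The north-west run had less third end groups and more links, so we let third end groups hold the rival branch. With odds o = p/(1 − p) and e the equivalents of third end groups charged, we define the fork number F = o·e, the odds of a link multiplied by the third end groups charged. East gives 0.215 equiv and north-west gives 0.199 equiv, so we carry their mean, F = 0.207 equiv.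

4. Our commitment. We read the flask at 17.7 %, and we book no gain for Wednesday's. On our reading, Saturday's first end groups find no partner, so Saturday's also stays at 17.7 %. Thursday's dose, taken at the chance that F gives, earns 8.6 percentage points. Tuesday's has no entry in this ledger, so we choose Thursday's.

5. The forecast holds that “the east flask has reached equilibrium” and gives 17.8 % (17.4 % to 18.2 %), 17.8 % after Wednesday's, 24 % after Saturday's, and Tuesday's as best, so it differs from us on the last two.

6. Result. The flask gives 17.6 %, then 17.6 % after Wednesday's and 17.6 % after Saturday's. The best remedy is Thursday's, gaining 12 points, more than our 8.6 points. Tuesday's, which we left unbooked, gains 7 points. Second end groups stand at 0 % at 6.00 h. The books close with links at 17.6 % and isomer of the product at 13.9 % of the first end groups charged, links of the second sort at 0.578 M, and decomposed reagent at 0.0928 M.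

    second end groups + third end groups → links of the second sort (k = 0.00350 M⁻¹ s⁻¹)
    third end groups ⇌ dormant form (K = 0.520, k = 8.38 × 10⁻⁴ s⁻¹)
    first end groups + second end groups → links (k = 0.00120 M⁻¹ s⁻¹)
    second end groups → decomposed reagent (k = 2.94 × 10⁻⁴ s⁻¹)
    links ⇌ isomer of the product (K = 0.788, k = 8.06 × 10⁻⁴ s⁻¹)

7. Neighbour. Take a neighbour flask, charged with 1.70 equiv of third end groups, with its other charges and its time as in the flask. Our fork number gives odds of 0.122 for the neighbour flask, so p = 10.9 %. In the neighbour flask, links come to 11.4 %, second end groups stand at 0 %, and isomer of the product holds 8.95 %.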